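The benzene ring of the phthalide is disconnected across C3a–C4 and C7–C7a. A thermal Diels–Alder benzannulation joins a C4–C7 diene, already oxygenated at C5 and C7, to an enantiopure 4-silyloxy-2-ynoate. The alkyne carbons of the ynoate become C7a (bearing the C1 carboxyl) and C3a (bearing the C3 carbinol), and aromatisation follows by loss of methanol and silicon. One operation thus builds the arene with all four substituents in unambiguous positions and leaves C3 untouched. The ynoate precursor carries the (S)-configured, silyl-protected carbinol and the full side chain, with its 1,4-diketone masked as two dioxolanes. The lactone is closed only at the end.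

Key step: step 8

Remark (assumption): (R,R)-ProPhenol is assumed to deliver the alkynyl group to the aldehyde face that gives the (S)-carbinol 11. This sense is to be confirmed on 11 by MTPA ester analysis; if it proves opposite, the (S,S)-ligand is used with no other change.

Step 1
Reactants: 1 2-methylfuran; 2 11-bromoundec-1-ene
Product: 4 2-methyl-5-(undec-10-en-1-yl)furan, via furyllithium 3 (not isolated)
Conditions: n-BuLi, THF, −20 → 0 °C; then 2, 0 °C → rt
Reagents that add atoms: none
Why: n-BuLi deprotonates 2-methylfuran at its only free alpha position (C5), and the resulting 2-furyllithium should displace bromide from the unhindered primary bromide in an SN2 alkylation, the remote terminal alkene being inert to both reagents.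

Step 2
Reactants: 4 2-methyl-5-(undec-10-en-1-yl)furan
Product: 5 hexadec-15-ene-2,5-dione
Conditions: AcOH–H2O (2:1), H2SO4 (cat.), 100 °C
Reagents that add atoms: water, O
Why: Acid-catalysed hydrolytic ring opening of a 2,5-dialkylfuran (the reverse of the Paal–Knorr furan synthesis) should unmask the 1,4-diketone, while the isolated monosubstituted alkene is not protonated by dilute aqueous acid.

Step 3
Reactants: 5 hexadec-15-ene-2,5-dione
Product: 6 2-methyl-2-{2-[2-(undec-10-en-1-yl)-1,3-dioxolan-2-yl]ethyl}-1,3-dioxolane
Conditions: HOCH2CH2OH (excess), p-TsOH·H2O (cat.), benzene, reflux, Dean–Stark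
Reagents that add atoms: ethylene glycol, OCCO
Why: Acid-catalysed ketalisation with azeotropic removal of water should convert both unhindered ketones into 1,3-dioxolanes, which protects the 1,4-diketone from enolisation, aldol chemistry and the organozinc reagent of step 5.

Step 4
Reactants: 6 2-methyl-2-{2-[2-(undec-10-en-1-yl)-1,3-dioxolan-2-yl]ethyl}-1,3-dioxolane
Product: 8 11,11:14,14-bis(ethylenedioxy)pentadecanal, via ozonide 7 (not isolated)
Conditions: O3, CH2Cl2, −78 °C; then PPh3, −78 °C → rt
Reagents that add atoms: ozone, [O-][O+]=O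
Why: Ozonolysis of the terminal alkene (1,3-dipolar cycloaddition, cycloreversion and recombination to the secondary ozonide) followed by reductive cleavage with the phosphine should give the aldehyde one carbon shorter, the dioxolanes having no acetal C–H and being inert to ozone at low temperature.

Step 5
Reactants: 8 11,11:14,14-bis(ethylenedioxy)pentadecanal; 9 methyl propiolate
Product: 11 methyl (S)-4-hydroxy-14,14:17,17-bis(ethylenedioxy)octadec-2-ynoate, via alkynylzinc 10 (not isolated)
Conditions: Zn(CH3)2 (3 equiv), (R,R)-ProPhenol [2,6-bis{[(R)-2-(hydroxydiphenylmethyl)pyrrolidin-1-yl]methyl}-4-methylphenol] (20 mol %), Ph3P=O (40 mol %), toluene, 0 °C; then 8 added slowly, 4 °C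
Reagents that add atoms: none
Why: In this catalytic enantioselective alkynylation of an aldehyde, Zn(CH3)2 zincates the acidic C–H of 9, and the chiral dinuclear complex formed in situ from Zn(CH3)2 and the ligand, which holds aldehyde and alkynyl group on neighbouring zinc atoms, should transfer the alkynyl group to one aldehyde face, so that the new C4 stereocentre is set (S) under catalyst control while slow addition of 8 suppresses its self-aldol reaction.

Step 6
Reactants: 11 methyl (S)-4-hydroxy-14,14:17,17-bis(ethylenedioxy)octadec-2-ynoate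
Product: 12 methyl (S)-4-(tert-butyldimethylsilyloxy)-14,14:17,17-bis(ethylenedioxy)octadec-2-ynoate
Conditions: TBSCl, imidazole, DMF, 0 °C → rt
Reagents that add atoms: tert-butyldimethylsilyl chloride, CC(C)(C)[Si](C)(C)Cl
Why: Standard O-silylation of a secondary alcohol through the N-silylimidazolium species should proceed without touching the stereocentre, imidazole being too weak a base to isomerise the 4-hydroxy-2-ynoate to an allenoate.

Step 7
Reactants: 13 methyl (E)-3-methoxybut-2-enoate
Product: 15 1,3-dimethoxy-1-(trimethylsilyloxy)buta-1,3-diene, via lithium dienolate 14 (not isolated)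
Conditions: LiN(iPr)2, THF, −78 °C; then TMSCl, −78 °C → rt; non-aqueous work-up, used directly
Reagents that add atoms: chlorotrimethylsilane, C[Si](C)(C)Cl
Why: Kinetic gamma-deprotonation of the beta-methoxy enoate by the hindered lithium amide gives the extended dienolate, which the hard silyl chloride should trap on oxygen to give the silyl ketene acetal diene (either geometry serves, since that carbon becomes planar).

Step 8
Reactants: 12 methyl (S)-4-(tert-butyldimethylsilyloxy)-14,14:17,17-bis(ethylenedioxy)octadec-2-ynoate; 15 1,3-dimethoxy-1-(trimethylsilyloxy)buta-1,3-diene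
Product: 18 methyl (S)-2-[1-(tert-butyldimethylsilyloxy)-11,11:14,14-bis(ethylenedioxy)pentadecyl]-6-hydroxy-4-methoxybenzoate, via cycloadduct 16 (not isolated), via aryl trimethylsilyl ether 17 (not isolated)
Conditions: 15 (3 equiv), toluene, 110 °C, sealed tube; then MeOH, K2CO3 (cat.), 0 °C
Reagents that add atoms: none
Why: The electron-rich diene 15 and the electron-poor ynoate 12 should combine in a normal-demand, concerted but asynchronous [4+2] cycloaddition in which the unsubstituted diene terminus (future C4) bonds to the ynoate beta carbon (future C3a) and the ketene acetal carbon (future C7) bonds to the alpha carbon (future C7a); the 1,4-cyclohexadiene 16 then aromatises by 1,4-elimination of methanol, and methanolysis of the aryl silyl ether 17 gives the phenol 18, hydrogen-bonded to the ester. The closest known reaction type is the Diels–Alder benzannulation of 1,3-dioxygenated silyl ketene acetal dienes with alk-2-ynoates to give resorcylate esters. The only ring formed, the benzene ring, is closed by the cycloaddition itself (a suprafacial 4π + 2π closure forming C4–C3a and C7–C7a), not by a separate cyclisation event. No stereocentre is created: C3 is carried in from 12, and the transient sp3 centre at C7 of 16 is erased on aromatisation. The step needs a single orientation and no erosion at C3: the orientation follows from matched polarisation (largest HOMO coefficient at the diene CH2, largest LUMO coefficient at the ynoate beta carbon), and the neutral, base-free thermal conditions give the silyl-protected propargylic centre no pathway to epimerise through an allenoate. Any adduct that aromatises by loss of silanol instead gives 19 directly and converges in step 9.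

Step 9
Reactants: 18 methyl (S)-2-[1-(tert-butyldimethylsilyloxy)-11,11:14,14-bis(ethylenedioxy)pentadecyl]-6-hydroxy-4-methoxybenzoate
Product: 19 methyl (S)-2-[1-(tert-butyldimethylsilyloxy)-11,11:14,14-bis(ethylenedioxy)pentadecyl]-4,6-dimethoxybenzoate
Conditions: MeI, K2CO3, acetone, 50 °C
Reagents that add atoms: iodomethane, CI
Why: Williamson O-methylation of the phenoxide should proceed once gentle heating overcomes the hydrogen bond of the phenol to the ester, and the silyl ether, dioxolanes and methyl ester are stable to carbonate in acetone.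

Step 10
Reactants: 19 methyl (S)-2-[1-(tert-butyldimethylsilyloxy)-11,11:14,14-bis(ethylenedioxy)pentadecyl]-4,6-dimethoxybenzoate
Product: 21 (S)-5,7-dimethoxy-3-(10,13-dioxotetradecyl)isobenzofuran-1(3H)-one (CJ-13,015), via hydroxy ester 20 (not isolated)
Conditions: 3 M aq. HCl–THF (1:3), rt → 45 °C
Reagents that add atoms: water, O
Why: Aqueous acid hydrolyses both dioxolanes and the silyl ether, and the freed benzylic hydroxyl of 20, held beside the ester, should close the five-membered lactone by intramolecular transesterification (5-exo-trig acyl substitution) without breaking any bond at C3, whose ionisation is disfavoured by the meta-placed methoxy groups and the ortho carbonyl, so the (S) configuration is retained.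

Compound list
1 | 2-methylfuran | Cc1ccco1 | starting material
2 | 11-bromoundec-1-ene | C=CCCCCCCCCCBr | starting material
3 | (5-methylfuran-2-yl)lithium | [Li]c1ccc(C)o1 | intermediate (not isolated)
4 | 2-methyl-5-(undec-10-en-1-yl)furan | Cc1ccc(CCCCCCCCCC=C)o1 | intermediate
5 | hexadec-15-ene-2,5-dione | CC(=O)CCC(=O)CCCCCCCCCC=C | intermediate
6 | 2-methyl-2-{2-[2-(undec-10-en-1-yl)-1,3-dioxolan-2-yl]ethyl}-1,3-dioxolane (bis(ethylene ketal) of 5) | CC1(CCC2(CCCCCCCCCC=C)OCCO2)OCCO1 | intermediate
7 | 3-{9-[2-(2-(2-methyl-1,3-dioxolan-2-yl)ethyl)-1,3-dioxolan-2-yl]nonyl}-1,2,4-trioxolane (secondary ozonide of 6) | CC1(CCC2(CCCCCCCCCC3OCOO3)OCCO2)OCCO1 | intermediate (not isolated)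
8 | 11,11:14,14-bis(ethylenedioxy)pentadecanal, i.e. 10-{2-[2-(2-methyl-1,3-dioxolan-2-yl)ethyl]-1,3-dioxolan-2-yl}decanal | CC1(CCC2(CCCCCCCCCC=O)OCCO2)OCCO1 | intermediate
9 | methyl propiolate | C#CC(=O)OC | starting material
10 | methyl 3-(methylzincio)prop-2-ynoate (alkynyl(methyl)zinc) | C[Zn]C#CC(=O)OC | intermediate (not isolated)
11 | methyl (S)-4-hydroxy-14,14:17,17-bis(ethylenedioxy)octadec-2-ynoate | COC(=O)C#C[C@@H](O)CCCCCCCCCC1(CCC2(C)OCCO2)OCCO1 | intermediate
12 | methyl (S)-4-(tert-butyldimethylsilyloxy)-14,14:17,17-bis(ethylenedioxy)octadec-2-ynoate | COC(=O)C#C[C@@H](O[Si](C)(C)C(C)(C)C)CCCCCCCCCC1(CCC2(C)OCCO2)OCCO1 | intermediate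
13 | methyl (E)-3-methoxybut-2-enoate | CO/C(C)=C/C(=O)OC | starting material
14 | lithium 1,3-dimethoxybuta-1,3-dien-1-olate | C=C(OC)C=C(OC)O[Li] | intermediate (not isolated)
15 | 1,3-dimethoxy-1-(trimethylsilyloxy)buta-1,3-diene | C=C(OC)C=C(OC)O[Si](C)(C)C | intermediate
16 | methyl 2-[(S)-1-(tert-butyldimethylsilyloxy)-11,11:14,14-bis(ethylenedioxy)pentadecyl]-4,6-dimethoxy-6-(trimethylsilyloxy)cyclohexa-1,4-diene-1-carboxylate (mixture at ring C6) | COC(=O)C1=C([C@@H](O[Si](C)(C)C(C)(C)C)CCCCCCCCCC2(CCC3(C)OCCO3)OCCO2)CC(OC)=CC1(OC)O[Si](C)(C)C | intermediate (not isolated)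
17 | methyl (S)-2-[1-(tert-butyldimethylsilyloxy)-11,11:14,14-bis(ethylenedioxy)pentadecyl]-4-methoxy-6-(trimethylsilyloxy)benzoate | COC(=O)c1c(O[Si](C)(C)C)cc(OC)cc1[C@@H](O[Si](C)(C)C(C)(C)C)CCCCCCCCCC1(CCC2(C)OCCO2)OCCO1 | intermediate (not isolated)
18 | methyl (S)-2-[1-(tert-butyldimethylsilyloxy)-11,11:14,14-bis(ethylenedioxy)pentadecyl]-6-hydroxy-4-methoxybenzoate | COC(=O)c1c(O)cc(OC)cc1[C@@H](O[Si](C)(C)C(C)(C)C)CCCCCCCCCC1(CCC2(C)OCCO2)OCCO1 | intermediate
19 | methyl (S)-2-[1-(tert-butyldimethylsilyloxy)-11,11:14,14-bis(ethylenedioxy)pentadecyl]-4,6-dimethoxybenzoate | COC(=O)c1c(OC)cc(OC)cc1[C@@H](O[Si](C)(C)C(C)(C)C)CCCCCCCCCC1(CCC2(C)OCCO2)OCCO1 | intermediate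
20 | methyl (S)-2-(1-hydroxy-11,14-dioxopentadecyl)-4,6-dimethoxybenzoate | COC(=O)c1c(OC)cc(OC)cc1[C@@H](O)CCCCCCCCCC(=O)CCC(C)=O | intermediate (not isolated)
21 | (S)-5,7-dimethoxy-3-(10,13-dioxotetradecyl)isobenzofuran-1(3H)-one (CJ-13,015) | COc1cc(OC)c2c(c1)[C@H](CCCCCCCCCC(=O)CCC(C)=O)OC2=O | target

Total step count: 10. Longest linear sequence: 9 steps (steps 1–6 and 8–10); step 7 is a one-step side branch that supplies the diene.

Steps most likely to fail

Step 8. The cycloaddition may be too slow for the internal, sterically shielded ynoate, so that the diene is consumed by thermal decomposition or protodesilylation before the ring forms, or aromatisation may stall at the cyclohexadiene stage. The fallback sets out from 12, changes the diene partner to a more nucleophilic one that reacts at lower temperature, and moves both O-methylations behind ring formation. Methyl acetoacetate is silylated (TMSCl, Et3N) to methyl 3-(trimethylsilyloxy)but-2-enoate F1, which is deprotonated with LiN(iPr)2 and silylated again to 1-methoxy-1,3-bis(trimethylsilyloxy)buta-1,3-diene F2. Cycloaddition of F2 to 12 (toluene, 80–100 °C), followed by methanolysis of the silyl ethers, should give with the same orientation methyl (S)-2-[1-(tert-butyldimethylsilyloxy)-11,11:14,14-bis(ethylenedioxy)pentadecyl]-4,6-dihydroxybenzoate F3. Double O-methylation of F3 (excess MeI, K2CO3, acetone, reflux) brings the route back at 19.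

Step 5. Facial discrimination may be insufficient with an unbranched, enolisable aliphatic aldehyde, or self-aldol of the aldehyde may outrun alkynyl transfer. The fallback sets out from 8 and separates carbon–carbon bond formation from the setting of configuration. Lithiated methyl propiolate (LiN(iPr)2, THF, −90 to −78 °C) is added to 8 to give racemic methyl (RS)-4-hydroxy-14,14:17,17-bis(ethylenedioxy)octadec-2-ynoate F4. Dess–Martin oxidation (NaHCO3, CH2Cl2) then gives methyl 14,14:17,17-bis(ethylenedioxy)-4-oxooctadec-2-ynoate F5. Midland reduction of F5 with (S)-Alpine-Borane (B-isopinocampheyl-9-borabicyclo[3.3.1]nonane made from (−)-α-pinene), in which the alkynyl group acts as the small substituent, should give the (S)-alcohol and rejoin the route at 11.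

Step 10. Cleavage of the hindered secondary benzylic silyl ether may lag behind ketal hydrolysis, so that forcing conditions expose the liberated 1,4-diketone to acid-promoted cyclodehydration or aldol condensation. The fallback sets out from 19 and stages the deprotection. Bu4NF (THF, 0 °C → rt) removes the silyl group, and the alkoxide so formed should lactonise at once to (S)-3-[10,10:13,13-bis(ethylenedioxy)tetradecyl]-5,7-dimethoxyisobenzofuran-1(3H)-one F6. Mild hydrolysis of the two dioxolanes of F6 (pyridinium p-toluenesulfonate, acetone–H2O, 50 °C) then gives 21.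

Further compounds
F1 | step 8 | methyl 3-(trimethylsilyloxy)but-2-enoate (E/Z mixture) | COC(=O)C=C(C)O[Si](C)(C)C
F2 | step 8 | 1-methoxy-1,3-bis(trimethylsilyloxy)buta-1,3-diene | C=C(O[Si](C)(C)C)C=C(OC)O[Si](C)(C)C
F3 | step 8 | methyl (S)-2-[1-(tert-butyldimethylsilyloxy)-11,11:14,14-bis(ethylenedioxy)pentadecyl]-4,6-dihydroxybenzoate | COC(=O)c1c(O)cc(O)cc1[C@@H](O[Si](C)(C)C(C)(C)C)CCCCCCCCCC1(CCC2(C)OCCO2)OCCO1
F4 | step 5 | methyl (RS)-4-hydroxy-14,14:17,17-bis(ethylenedioxy)octadec-2-ynoate (racemic) | COC(=O)C#CC(O)CCCCCCCCCC1(CCC2(C)OCCO2)OCCO1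
F5 | step 5 | methyl 14,14:17,17-bis(ethylenedioxy)-4-oxooctadec-2-ynoate | COC(=O)C#CC(=O)CCCCCCCCCC1(CCC2(C)OCCO2)OCCO1
F6 | step 10 | (S)-3-[10,10:13,13-bis(ethylenedioxy)tetradecyl]-5,7-dimethoxyisobenzofuran-1(3H)-one | COc1cc(OC)c2c(c1)[C@H](CCCCCCCCCC1(CCC3(C)OCCO3)OCCO1)OC2=O
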